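**Retrosynthetic overview**
1. The two esters come last: the 8,9-diol is acylated at the less hindered C8 hydroxyl (methacrylate) and then at C9 (acetate).
2. The ten-membered ring and the trans α-methylene lactone come from one C6–C7 bond: an intramolecular CrCl2 allylation of a (Z)-enal by a 2-(bromomethyl)enoate, followed by acid.
3. The 3(2H)-furanone is unmasked from a 3,5-disubstituted isoxazole (N–O cleavage, then the tertiary 10-OH closes onto C3). The isoxazole is made by a [3+2] nitrile oxide–alkyne cycloaddition that forms C2–C3.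
4. The alkyne half comes from benzyl β-L-arabinopyranoside (C8 and C9 bought, C10 set by substrate-controlled MeMgBr addition). The nitrile oxide half comes from 3-methylfuran-2(5H)-one, whose ring fixes the Z olefin.
5. Ring order: isoxazole → furanone → ten-membered carbocycle → lactone.

Assumption: benzyl β-L-arabinopyranoside and 3-methylfuran-2(5H)-one are bought as such; locants C1–C15 are the germacrane positions of the target (C1 ketone, C3–O–C10 bridge, C6/C7 lactone fusion).

**Route**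

Step 1
Reactants: 1 benzyl β-L-arabinopyranoside
Product: 2 benzyl 3,4-O-isopropylidene-β-L-arabinopyranoside
Conditions: 2,2-dimethoxypropane, TsOH (cat.), DMF, 25 °C
Reagents that add atoms: 2,2-dimethoxypropane COC(C)(C)OC
Why: Acid-catalysed transacetalisation (acetonide formation) takes only the cis-3,4-diol and leaves 2-OH free, with no stereocentre touched.

Step 2
Reactants: 2 benzyl 3,4-O-isopropylidene-β-L-arabinopyranoside
Product: 3 benzyl 3,4-O-isopropylidene-β-L-erythro-pentopyranosid-2-ulose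
Conditions: Dess–Martin periodinane, CH2Cl2, 25 °C
Reagents that add atoms: none
Why: Dess–Martin oxidation of the only free (secondary) alcohol gives the 2-ulose while both acetals are inert.

Step 3
Reactants: 3 benzyl 3,4-O-isopropylidene-β-L-erythro-pentopyranosid-2-ulose
Product: 4 benzyl 3,4-O-isopropylidene-2-C-methyl-β-L-ribopyranoside
Conditions: MeMgBr, Et2O, −78 to 0 °C
Reagents that add atoms: methylmagnesium bromide C[Mg]Br
Why: Grignard addition occurs on the convex face opposite the cis-fused acetonide, helped by magnesium chelation to the cis anomeric oxygen, so methyl ends cis to OBn and the quaternary carbinol (future C10, L-ribo) is set by the sugar.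

Step 4
Reactants: 4 benzyl 3,4-O-isopropylidene-2-C-methyl-β-L-ribopyranoside
Product: 5 3,4-O-isopropylidene-2-C-methyl-L-ribopyranose
Conditions: H2 (1 atm), Pd/C, EtOAc, 25 °C
Reagents that add atoms: none
Why: Hydrogenolysis of the benzyl glycoside frees the hemiacetal; the acetonide and tertiary alcohol are untouched.

Step 5
Reactants: 5 3,4-O-isopropylidene-2-C-methyl-L-ribopyranose
Product: 6 (2R)-2-[(4S,5S)-5-(hydroxymethyl)-2,2-dimethyl-1,3-dioxolan-4-yl]but-3-yn-2-ol
Conditions: dimethyl (1-diazo-2-oxopropyl)phosphonate, K2CO3, MeOH, 25 °C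
Reagents that add atoms: dimethyl (1-diazo-2-oxopropyl)phosphonate CC(=O)C(=[N+]=[N-])P(=O)(OC)OC
Why: Seyferth–Gilbert homologation (Ohira–Bestmann variant) turns the open aldehyde form of the lactol into the terminal alkyne and releases the C7 primary alcohol; the α-carbon is quaternary and cannot epimerise.

Step 6
Reactants: 7 3-methylfuran-2(5H)-one
Product: 9 (2Z)-4-hydroxy-2-methylbut-2-enal oxime, via lactol 8 (not isolated)
Conditions: iBu2AlH, CH2Cl2, −78 °C; then MeOH, 50% aq. NH2OH, −78 to 25 °C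
Reagents that add atoms: hydroxylamine NO
Why: 1,2-Reduction of the butenolide gives the lactol, whose open hydroxy-enal form is trapped by oxime condensation, so the Z geometry of C4=C5 is inherited from the ring.

Step 7
Reactants: 9 (2Z)-4-hydroxy-2-methylbut-2-enal oxime
Product: 11 (2Z)-4-(tert-butyldimethylsilyloxy)-2-methylbut-2-enal oxime, via bis-silyl ether 10 (not isolated)
Conditions: TBSCl (2.2 equiv), imidazole, DMF, 0 °C; then K2CO3 (cat.), MeOH, 0 °C
Reagents that add atoms: tert-butyldimethylsilyl chloride CC(C)(C)[Si](C)(C)Cl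
Why: Exhaustive silylation followed by selective methanolysis of the labile O-silyl oxime leaves only the primary allylic silyl ether, which prevents the Z-hydroxyl from trapping the nitrile oxide in the next step.

Step 8
Reactants: 11 (2Z)-4-(tert-butyldimethylsilyloxy)-2-methylbut-2-enal oxime (1.5 equiv), 6 (2R)-2-[(4S,5S)-5-(hydroxymethyl)-2,2-dimethyl-1,3-dioxolan-4-yl]but-3-yn-2-ol
Product: 14 3-[(2Z)-4-(tert-butyldimethylsilyloxy)but-2-en-2-yl]-5-[(1S)-1-hydroxy-1-{(4S,5S)-5-(hydroxymethyl)-2,2-dimethyl-1,3-dioxolan-4-yl}ethyl]isoxazole, via hydroximoyl chloride 12 (not isolated), via nitrile oxide 13 (not isolated)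
Conditions: NCS, DMF, 25 °C; then 6, KHCO3, EtOAc, 25 °C
Reagents that add atoms: none
Why: Huisgen [3+2] cycloaddition of the slowly generated nitrile oxide to the terminal alkyne gives the 3,5-disubstituted isoxazole regioselectively (oxygen on the substituted alkyne carbon), forming C2–C3 and the masked furanone ring without touching the stereocentres or the Z olefin.

Step 9
Reactants: 14 the isoxazole
Product: 16 (2S)-5-[(2Z)-4-(tert-butyldimethylsilyloxy)but-2-en-2-yl]-2-[(4S,5S)-5-(hydroxymethyl)-2,2-dimethyl-1,3-dioxolan-4-yl]-2-methylfuran-3(2H)-one, via enaminone 15 (not isolated)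
Conditions: Mo(CO)6, MeCN/H2O, 80 °C; then AcOH/THF/H2O, 25 °C
Reagents that add atoms: none
Why: Reductive N–O cleavage gives the Z-enaminone, and mild acid lets the tertiary 10-OH displace ammonia at C3 (cyclodehydration) to the 3(2H)-furanone, with C10 retained and silyl ether and acetonide intact.

Step 10
Reactants: 16 the furanone alcohol
Product: 17 (4R,5S)-5-{(2S)-5-[(2Z)-4-(tert-butyldimethylsilyloxy)but-2-en-2-yl]-2-methyl-3-oxo-2,3-dihydrofuran-2-yl}-2,2-dimethyl-1,3-dioxolane-4-carbaldehyde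
Conditions: Dess–Martin periodinane, pyridine, CH2Cl2, 0 °C
Reagents that add atoms: none
Why: Buffered Dess–Martin oxidation of the single free primary alcohol gives the C7 aldehyde without epimerising the adjacent C8 centre.

Step 11
Reactants: 17 the C7 aldehyde
Product: 18 methyl 2-{hydroxy[(4S,5S)-5-{(2S)-5-[(2Z)-4-(tert-butyldimethylsilyloxy)but-2-en-2-yl]-2-methyl-3-oxo-2,3-dihydrofuran-2-yl}-2,2-dimethyl-1,3-dioxolan-4-yl]methyl}prop-2-enoate (carbinol epimers)
Conditions: iBu2AlH, NMO, methyl propiolate, THF, 0 °C; then 17, 0 to 25 °C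
Reagents that add atoms: methyl propiolate C#CC(=O)OC
Why: Hydroalumination of the propiolate gives an α-(methoxycarbonyl)vinylalane that adds to the aldehyde as a non-basic Morita–Baylis–Hillman equivalent; the new carbinol centre is irrelevant because step 14 erases it.

Step 12
Reactants: 18 the silyl ether
Product: 19 the corresponding C6 primary allylic alcohol (C7 carbinol epimers; C8, C9, C10 and Z olefin unchanged)
Conditions: HF·pyridine, pyridine, THF, 0 to 25 °C
Reagents that add atoms: none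
Why: Buffered fluoride desilylation removes the silyl group; acetonide, furanone and acrylate tolerate it.

Step 13
Reactants: 19 the diol
Product: 20 the (Z)-enal: methyl 2-{hydroxy[(4S,5S)-5-{(2S)-2-methyl-3-oxo-5-[(2Z)-4-oxobut-2-en-2-yl]-2,3-dihydrofuran-2-yl}-2,2-dimethyl-1,3-dioxolan-4-yl]methyl}prop-2-enoate
Conditions: MnO2, CH2Cl2, 25 °C
Reagents that add atoms: none
Why: MnO2 oxidises only the electron-rich primary allylic alcohol, leaving the deactivated secondary alcohol next to the acrylate.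

Step 14
Reactants: 20 the enal alcohol
Product: 21 methyl (2Z)-2-(bromomethyl)-3-[(4S,5S)-5-{(2S)-2-methyl-3-oxo-5-[(2Z)-4-oxobut-2-en-2-yl]-2,3-dihydrofuran-2-yl}-2,2-dimethyl-1,3-dioxolan-4-yl]prop-2-enoate
Conditions: NBS, Me2S, CH2Cl2, −20 to 0 °C
Reagents that add atoms: N-bromosuccinimide O=C1CCC(=O)N1Br
Why: Corey–Kim-type activation followed by SN2′ attack of bromide gives the rearranged, thermodynamically favoured (Z)-2-(bromomethyl)enoate and removes the C7 carbinol centre.

Step 15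
Reactants: 21 the bromo enal
Product: 24 8,9-dihydroxy-1-oxo-3,10-epoxygermacra-2,4(Z),11(13)-trien-12,6-olide (all stereocentres as in 26), via hydroxy ester 22 (not isolated), via lactone acetonide 23 (not isolated)
Conditions: CrCl2 (10 equiv), THF (3 mM), 25 °C; then 2 M aq. HCl, 40 °C
Reagents that add atoms: none
Why: In this intramolecular Nozaki–Hiyama (Barbier) allylation the allylchromium adds at its γ-carbon through a chair transition state with both ring bonds pseudo-equatorial (6,7-anti, hence the trans lactone), on the π-face fixed by the C8 centre of the cis-acetonide turn (6R,7S), and the acid quench lactonises and removes the acetonide.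

Step 16
Reactants: 24 the diol lactone
Product: 25 the 8-O-methacrylate with free 9-OH
Conditions: methacrylic anhydride (1.2 equiv), Et3N, DMAP (cat.), CH2Cl2, −20 °C
Reagents that add atoms: methacrylic anhydride CC(=C)C(=O)OC(=O)C(C)=C
Why: DMAP-catalysed acylation is kinetically selective for the C8 hydroxyl because the C9 hydroxyl is neopentyl-like next to quaternary C10.

Step 17
Reactants: 25 the 8-O-methacrylate
Product: 26 (4Z,6R,7S,8S,9S,10S)-9-acetoxy-8-methacryloyloxy-1-oxo-3,10-epoxygermacra-2,4,11(13)-trien-12,6-olide (CNP0365569.2)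
Conditions: Ac2O, pyridine, DMAP, CH2Cl2, 25 °C
Reagents that add atoms: acetic anhydride CC(=O)OC(C)=O
Why: Forcing DMAP-catalysed acetylation esterifies the remaining hindered secondary alcohol and changes no stereocentre.

**Compound list**
1 | benzyl β-L-arabinopyranoside | c1ccccc1CO[C@H]2OC[C@H](O)[C@H](O)[C@H]2O | starting material
2 | benzyl 3,4-O-isopropylidene-β-L-arabinopyranoside | c1ccccc1CO[C@H]2OC[C@@H]3OC(C)(C)O[C@@H]3[C@H]2O | intermediate
3 | benzyl 3,4-O-isopropylidene-β-L-erythro-pentopyranosid-2-ulose | c1ccccc1CO[C@H]2OC[C@@H]3OC(C)(C)O[C@@H]3C2=O | intermediate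
4 | benzyl 3,4-O-isopropylidene-2-C-methyl-β-L-ribopyranoside | c1ccccc1CO[C@H]2OC[C@@H]3OC(C)(C)O[C@@H]3[C@]2(C)O | intermediate
5 | 3,4-O-isopropylidene-2-C-methyl-L-ribopyranose (anomer mixture) | OC1OC[C@@H]2OC(C)(C)O[C@@H]2[C@]1(C)O | intermediate
6 | (2R)-2-[(4S,5S)-5-(hydroxymethyl)-2,2-dimethyl-1,3-dioxolan-4-yl]but-3-yn-2-ol | OC[C@@H]1OC(C)(C)O[C@@H]1[C@](C#C)(C)O | intermediate
7 | 3-methylfuran-2(5H)-one | CC1=CCOC1=O | starting material
8 | 3-methyl-2,5-dihydrofuran-2-ol (lactol) | CC1=CCOC1O | intermediate (not isolated)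
9 | (2Z)-4-hydroxy-2-methylbut-2-enal oxime | OC/C=C(/C)C=NO | intermediate
10 | (2Z)-4-(tert-butyldimethylsilyloxy)-2-methylbut-2-enal O-(tert-butyldimethylsilyl)oxime | CC(C)(C)[Si](C)(C)OC/C=C(/C)C=NO[Si](C)(C)C(C)(C)C | intermediate (not isolated)
11 | (2Z)-4-(tert-butyldimethylsilyloxy)-2-methylbut-2-enal oxime | CC(C)(C)[Si](C)(C)OC/C=C(/C)C=NO | intermediate
12 | (2Z)-4-(tert-butyldimethylsilyloxy)-N-hydroxy-2-methylbut-2-enimidoyl chloride | CC(C)(C)[Si](C)(C)OC/C=C(/C)C(Cl)=NO | intermediate (not isolated)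
13 | (2Z)-4-(tert-butyldimethylsilyloxy)-2-methylbut-2-enenitrile oxide | CC(C)(C)[Si](C)(C)OC/C=C(/C)C#[N+][O-] | intermediate (not isolated)
14 | 3-[(2Z)-4-(tert-butyldimethylsilyloxy)but-2-en-2-yl]-5-[(1S)-1-hydroxy-1-{(4S,5S)-5-(hydroxymethyl)-2,2-dimethyl-1,3-dioxolan-4-yl}ethyl]isoxazole | OC[C@@H]1OC(C)(C)O[C@@H]1[C@](c2cc(/C(C)=C\CO[Si](C)(C)C(C)(C)C)no2)(C)O | intermediate
15 | (2S,4Z,6Z)-5-amino-8-(tert-butyldimethylsilyloxy)-2-hydroxy-2-[(4S,5S)-5-(hydroxymethyl)-2,2-dimethyl-1,3-dioxolan-4-yl]-6-methylocta-4,6-dien-3-one (enaminone) | OC[C@@H]1OC(C)(C)O[C@@H]1[C@](C(=O)/C=C(\N)/C(C)=C\CO[Si](C)(C)C(C)(C)C)(C)O | intermediate (not isolated)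
16 | (2S)-5-[(2Z)-4-(tert-butyldimethylsilyloxy)but-2-en-2-yl]-2-[(4S,5S)-5-(hydroxymethyl)-2,2-dimethyl-1,3-dioxolan-4-yl]-2-methylfuran-3(2H)-one | OC[C@@H]1OC(C)(C)O[C@@H]1[C@]2(C)OC(=CC2=O)/C(C)=C\CO[Si](C)(C)C(C)(C)C | intermediate
17 | (4R,5S)-5-{(2S)-5-[(2Z)-4-(tert-butyldimethylsilyloxy)but-2-en-2-yl]-2-methyl-3-oxo-2,3-dihydrofuran-2-yl}-2,2-dimethyl-1,3-dioxolane-4-carbaldehyde | O=C[C@@H]1OC(C)(C)O[C@@H]1[C@]2(C)OC(=CC2=O)/C(C)=C\CO[Si](C)(C)C(C)(C)C | intermediate
18 | methyl 2-{hydroxy[(4S,5S)-5-{(2S)-5-[(2Z)-4-(tert-butyldimethylsilyloxy)but-2-en-2-yl]-2-methyl-3-oxo-2,3-dihydrofuran-2-yl}-2,2-dimethyl-1,3-dioxolan-4-yl]methyl}prop-2-enoate (carbinol epimers) | C=C(C(=O)OC)C(O)[C@@H]1OC(C)(C)O[C@@H]1[C@]2(C)OC(=CC2=O)/C(C)=C\CO[Si](C)(C)C(C)(C)C | intermediate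
19 | methyl 2-{hydroxy[(4S,5S)-5-{(2S)-5-[(2Z)-4-hydroxybut-2-en-2-yl]-2-methyl-3-oxo-2,3-dihydrofuran-2-yl}-2,2-dimethyl-1,3-dioxolan-4-yl]methyl}prop-2-enoate (carbinol epimers) | C=C(C(=O)OC)C(O)[C@@H]1OC(C)(C)O[C@@H]1[C@]2(C)OC(=CC2=O)/C(C)=C\CO | intermediate
20 | methyl 2-{hydroxy[(4S,5S)-5-{(2S)-2-methyl-3-oxo-5-[(2Z)-4-oxobut-2-en-2-yl]-2,3-dihydrofuran-2-yl}-2,2-dimethyl-1,3-dioxolan-4-yl]methyl}prop-2-enoate (carbinol epimers) | C=C(C(=O)OC)C(O)[C@@H]1OC(C)(C)O[C@@H]1[C@]2(C)OC(=CC2=O)/C(C)=C\C=O | intermediate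
21 | methyl (2Z)-2-(bromomethyl)-3-[(4S,5S)-5-{(2S)-2-methyl-3-oxo-5-[(2Z)-4-oxobut-2-en-2-yl]-2,3-dihydrofuran-2-yl}-2,2-dimethyl-1,3-dioxolan-4-yl]prop-2-enoate | BrC/C(C(=O)OC)=C\[C@@H]1OC(C)(C)O[C@@H]1[C@]2(C)OC(=CC2=O)/C(C)=C\C=O | intermediate
22 | methyl 2-[6-hydroxy-8,9-(isopropylidenedioxy)-1-oxo-3,10-epoxygermacra-2,4(Z)-dien-7-yl]prop-2-enoate (stereocentres as in 26) | CC1(C)O[C@H]2[C@@H](C(=C)C(=O)OC)[C@H](O)/C=C(/C)C3=CC(=O)[C@@](C)(O3)[C@H]2O1 | intermediate (not isolated)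
23 | 8,9-O-isopropylidene-8,9-dihydroxy-1-oxo-3,10-epoxygermacra-2,4(Z),11(13)-trien-12,6-olide (stereocentres as in 26) | CC1(C)O[C@H]2[C@H]3C(=C)C(=O)O[C@@H]3/C=C(/C)C3=CC(=O)[C@@](C)(O3)[C@H]2O1 | intermediate (not isolated)
24 | 8,9-dihydroxy-1-oxo-3,10-epoxygermacra-2,4(Z),11(13)-trien-12,6-olide (stereocentres as in 26) | O[C@H]1[C@H]2C(=C)C(=O)O[C@@H]2/C=C(/C)C2=CC(=O)[C@@](C)(O2)[C@H]1O | intermediate
25 | 9-hydroxy-8-methacryloyloxy-1-oxo-3,10-epoxygermacra-2,4(Z),11(13)-trien-12,6-olide (stereocentres as in 26) | C=C(C)C(=O)O[C@H]1[C@H]2C(=C)C(=O)O[C@@H]2/C=C(/C)C2=CC(=O)[C@@](C)(O2)[C@H]1O | intermediate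
26 | (4Z,6R,7S,8S,9S,10S)-9-acetoxy-8-methacryloyloxy-1-oxo-3,10-epoxygermacra-2,4,11(13)-trien-12,6-olide | C=C(C)C(=O)O[C@H]1[C@H]2C(=C)C(=O)O[C@@H]2/C=C(/C)C2=CC(=O)[C@@](C)(O2)[C@H]1OC(C)=O | target

**Step count**
Total: 17 steps. Longest linear sequence: 15 steps (steps 1–5, then 8–17); steps 6–7 form the short side branch.

**Three steps most likely to fail**

Step 15 (ring closure) is the weakest point. The 6,7-anti outcome rests on the usual chair preference of allylchromium reagents, but which π-face of C7 the tethered aldehyde takes is decided by the C8 allylic centre and is not secure; the conformer with the C8 hydrogen in the plane would give 6S,7R. If that isomer dominates, the fallback sets out from aldehyde 17 and returns at 25. K2CO3 in MeOH epimerises the cis-dioxolane aldehyde to the more stable trans-dioxolane aldehyde F2 (C8 inverted). The operations of steps 11–15 are then repeated on it: vinylalane addition gives the acrylate adduct F3, HF·pyridine the allylic alcohol F4, MnO2 the enal F5, NBS/Me2S the allylic bromide F6, and CrCl2 closes the ring through the hydroxy ester F7 and the lactone acetonide F8 to the 8-epi diol F9. With C8 inverted, the same intrinsic facial preference should now deliver 6R,7S. A Mitsunobu esterification of F9 with methacrylic acid (PPh3, DIAD) at the less hindered C8 hydroxyl then inverts C8 and installs the ester in one operation, giving 25.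

Step 16 (regioselective acylation) relies only on the steric difference between the C8 and C9 hydroxyls. If mixtures or bis-acylation result, the fallback sets out from diol 24 and returns at 26 with the order of esterification reversed. Trimethyl orthoacetate with PPTS gives the cyclic 8,9-orthoacetate F10; mild aqueous acetic acid opens it to the ester on the more hindered oxygen, the 9-O-acetyl 8-alcohol F11; methacrylic anhydride with catalytic Sc(OTf)3 (acidic conditions suppress 9→8 acetyl migration) then gives 26.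

Step 5 (alkyne formation) asks a pyranose lactol with a free tertiary α-hydroxyl to react through a small equilibrium amount of aldehyde, and may be slow or low-yielding. The fallback sets out from lactol 5 and returns at 6. Wittig chloromethylenation with Ph3P=CHCl (from (chloromethyl)triphenylphosphonium chloride and n-BuLi, THF) opens the ring to the chloroalkene F1 (E/Z mixture), and excess n-BuLi at −78 °C eliminates HCl from F1 to give alkyne 6.

**Further compounds**
F1 | step 5 | (2R)-4-chloro-2-[(4S,5S)-5-(hydroxymethyl)-2,2-dimethyl-1,3-dioxolan-4-yl]but-3-en-2-ol (E/Z mixture) | OC[C@@H]1OC(C)(C)O[C@@H]1[C@](C=CCl)(C)O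
F2 | step 15 | 8-epi-17, trans-dioxolane aldehyde (4S,5S) | O=C[C@H]1OC(C)(C)O[C@@H]1[C@]2(C)OC(=CC2=O)/C(C)=C\CO[Si](C)(C)C(C)(C)C
F3 | step 15 | 8-epi-18, acrylate adduct (carbinol epimers) | C=C(C(=O)OC)C(O)[C@H]1OC(C)(C)O[C@@H]1[C@]2(C)OC(=CC2=O)/C(C)=C\CO[Si](C)(C)C(C)(C)C
F4 | step 15 | 8-epi-19, allylic alcohol | C=C(C(=O)OC)C(O)[C@H]1OC(C)(C)O[C@@H]1[C@]2(C)OC(=CC2=O)/C(C)=C\CO
F5 | step 15 | 8-epi-20, (Z)-enal | C=C(C(=O)OC)C(O)[C@H]1OC(C)(C)O[C@@H]1[C@]2(C)OC(=CC2=O)/C(C)=C\C=O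
F6 | step 15 | 8-epi-21, (Z)-allylic bromide | BrC/C(C(=O)OC)=C\[C@H]1OC(C)(C)O[C@@H]1[C@]2(C)OC(=CC2=O)/C(C)=C\C=O
F7 | step 15 | 8-epi-22, macrocyclic hydroxy ester | CC1(C)O[C@@H]2[C@@H](C(=C)C(=O)OC)[C@H](O)/C=C(/C)C3=CC(=O)[C@@](C)(O3)[C@H]2O1
F8 | step 15 | 8-epi-23, lactone acetonide | CC1(C)O[C@@H]2[C@H]3C(=C)C(=O)O[C@@H]3/C=C(/C)C3=CC(=O)[C@@](C)(O3)[C@H]2O1
F9 | step 15 | 8-epi-24, 8-epi diol lactone | O[C@@H]1[C@H]2C(=C)C(=O)O[C@@H]2/C=C(/C)C2=CC(=O)[C@@](C)(O2)[C@H]1O
F10 | step 16 | 8,9-O-(1-methoxyethylidene) derivative of 24 (cyclic orthoacetate, epimers at the orthoester carbon) | COC1(C)O[C@H]2[C@H]3C(=C)C(=O)O[C@@H]3/C=C(/C)C3=CC(=O)[C@@](C)(O3)[C@H]2O1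
F11 | step 16 | 9-acetoxy-8-hydroxy-1-oxo-3,10-epoxygermacra-2,4(Z),11(13)-trien-12,6-olide | O[C@H]1[C@H]2C(=C)C(=O)O[C@@H]2/C=C(/C)C2=CC(=O)[C@@](C)(O2)[C@H]1OC(C)=O
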